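## Structural features

The target is the (E)-4-hydroxycinnamate of a guaiane (hydroazulene) diol. A cyclopentane (C1–C5) is fused along C1–C5 to a seven-membered ring (C1, C5, C6–C10) whose only alkene is the tetrasubstituted C1=C10 bond. Methyl groups sit on C4 and C10, a 2-hydroxyprop-2-yl group (C11) on C7 and the ester oxygen on C8.

The four stereocentres form two adjacent pairs, C4/C5 and C7/C8, separated by the C6 methylene; the configuration is (4S,5S,7S,8S). In the usual drawing the C4 methyl and the C7 side chain are β, and H5 and O8 are α. C6 therefore leaves C5 on the same face as the C4 methyl, the more crowded face of the five-membered ring, and the C7 and C8 substituents are trans.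

The fragile groups are the coumarate (free phenol, base-labile ester, photo-isomerisable alkene), the tertiary alcohol, and the C1=C10 alkene, which migrates under acid.

The real difficulty is threefold: a seven-membered ring with the alkene fixed between C1 and C10, a ring-fusion centre whose C6 branch is cis to the neighbouring methyl, and the relay of configuration from C5 across C6 to C7 and C8.

The key step uses the fact that C9–C10–C1–C5–C6 is a vinylcyclopropane in disguise. The cyclopropane is C1–C5–C6 fused to the cyclopentane, and the isopropenyl group supplies C10, C9 and the C10 methyl. C7–C8 is an alkyne that already carries the complete C11 carbinol.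

## Logic of the disconnections

**17 ⇒ 16 ⇒ 12 + 15.** The acyl–O8 bond is cut because it is the only bond joining two independent halves. The phenol is masked as a silyl ether (16) so that the acid partner cannot acylate itself. The gain is a diol and a simple cinnamic acid. The forward step must acylate the secondary hydroxyl of 12 and leave the tertiary one alone, and the unmasking must spare the ester and the C1=C10 alkene.

**15 ⇒ 13.** Only Si–O bonds are cut. The forward step must silylate the phenol and leave the carboxyl free, which is done by bis-silylation and hydrolysis of the labile silyl ester.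

**12 ⇒ 10.** The C8–O and C7–H bonds are cut together, which removes both C7 and C8 as stereocentres and leaves a trisubstituted alkene. The forward step must place oxygen on C8, add syn (which gives the trans C7/C8 relationship), choose the α face, and leave C1=C10 untouched.

**10 ⇒ 8 + 9.** The C6–C7 and C8–C9 bonds are cut. This takes the seven-membered ring apart into a five-carbon vinylcyclopropane and a two-carbon alkyne that brings C11 with its oxygen. No stereocentre is made in the forward direction, and 8 and 10 carry C4 and C5 exactly as in 17. The forward step must cleave C1–C6 and not C1–C5, and must orient the alkyne with its substituted carbon toward C6.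

**8 ⇒ 7.** The C9=C10 alkene is traced back to a tertiary carbinol. The isopropenyl group cannot be present while the C4 methyl is set by hydrogenation, so it is kept latent as the hydrate. The forward step needs a dehydration that does not let a cyclopropylcarbinyl cation rearrange; only methyl hydrogens are available, so the regiochemistry is unambiguous.

**7 ⇒ 6 ⇒ 5.** The C4 stereocentre is cut back to an exocyclic methylene and then to a ketone. The forward hydrogenation must occur on the face away from the cyclopropane, which places the methyl cis to it as 17 requires.

**5 ⇒ 4 ⇒ 3.** The cyclopropane bonds C1–C6 and C5–C6 are cut. The ring carbinol of 3 is a temporary control element: it directs the methylene to its own face and is then oxidised away, leaving the ring fusion as the only stereochemical information. The forward step needs an electron-rich alkene and clean cis delivery.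

**3 ⇒ 2 ⇒ 1.** Two C–CH3 bonds at the future C10 are cut back to an ester, and the carbinol to a ketone. Adding the methyl groups before cyclopropanation turns an electron-poor enoate into a trisubstituted allylic alkene, which suits the zinc carbenoid far better. The forward reduction must set the (S)-carbinol, on which the absolute configuration of the whole route depends.

## Other disconnections considered

**Alternative 1:** The cut is C5–C6, paired with the C10–O bond of a seven-membered lactone, A1. Its silyl ketene acetal (LiN(i-Pr)2, Me3SiCl) would undergo an Ireland–Claisen ring contraction to the acid A2, closing the carbocycle and creating C1=C10.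
- In its favour: a concerted suprafacial shift would transfer the C10 configuration of A1 to C5 predictably, and the alkene position is fixed by the mechanism. The C7/C8/C11 oxygen pattern is already in place as an acetonide, so the trans C7/C8 relationship is settled before the ring is closed. On this last point the alternative is better than the chosen plan, which decides C7 and C8 by a late facial selection.
- Against it here: the lactone ring forces a boat transition state, and the new bond must form on the cyclopentene face syn to the C4 methyl. The tertiary allylic ester of A1 can ionise or eliminate instead of rearranging. A2 carries a C6 carboxyl that the target lacks, so a radical decarboxylation to A4 and an acetonide cleavage must follow.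
- Comparison: structurally it needs a four-stereocentre medium-ring lactone against a ten-carbon bicyclic hydrocarbon; mechanistically it is at least as predictable as an untested cycloaddition; in step economy it is clearly longer.

**Alternative 2:** The cut is C1–C5, paired with cleavage of C5–C10 in a trans-decalin. Buffered solvolysis of the equatorial mesylate A3 would move C5 from C10 to C1 and the C10 cation would lose H1, giving the hydroazulene acetonide A4. Acetonide hydrolysis would then lead to 12.
- In its favour: the ring reorganisation is a long-established reaction type for exactly this skeleton class, and the equatorial leaving group is antiperiplanar to the migrating bond, so C5 migrates with retention. Chair-based control in a decalin is dependable for C5, C7 and C8. On strength of precedent for the key step this alternative is better than the chosen plan.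
- Against it here: A3 has six stereocentres, and its C4 methyl must be axial and syn to the angular methyl, the less stable arrangement. The C10 cation can also lose a proton from C9 or from the methyl group, so the alkene position is not guaranteed.
- Comparison: structurally and in step economy it is much heavier than the chosen plan (which builds the ring from two small pieces in one step); mechanistically it is the safer key step.

**Alternative 3:** The cut is C8–C9. Zerovalent palladium, Pd(PPh3)4, would ionise the tertiary allylic carbonate A5 and the tethered nitronate carbon C8 would attack the allyl terminus C9, giving the nitro compound A6 with C1=C10 in place.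
- In its favour: conditions are mild, only one C–C bond is formed in the ring closure so no alkyne orientation is at issue, and C7 is set before cyclisation. The nitro-bearing C8 can equilibrate to the trans arrangement. On control of C7 this alternative is the equal of or better than the chosen plan.
- Against it here: seven-membered closure at C9 competes with attack at the internal terminus C1, which closes a five-membered ring. The nitro group must then be exchanged for a hydroxyl through the ketone A7, whose β,γ-alkene can slip into conjugation, and the ketone must be reduced selectively. A5 itself needs the cis C4/C5 relationship that is awkward to set on a cyclopentane.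
- Comparison: mechanistically well understood, structurally a more demanding precursor, and several steps longer because of the functional-group exchange at C8.

Key step: step 8

Assumption: guaiane numbering is used for the carbocycle throughout, and the oxazaborolidine enantiomer in step 1 is the one that the usual large-group/small-group model (alkenyl arm large) assigns to the (S)-alcohol.

## Steps

**Step 1**
Reactants: 1 methyl 3-oxocyclopent-1-ene-1-carboxylate
Product: 2 methyl (S)-3-hydroxycyclopent-1-ene-1-carboxylate
Conditions: (R)-2-methyl-CBS-oxazaborolidine (10 mol%), BH3·SMe2 (0.6 equiv), THF, −20 °C; then MeOH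
Reagents that add atoms: none
Why: Corey–Bakshi–Shibata reduction; the ketone should bind the catalyst with the enoate arm as the large group, so hydride is delivered to one face and the (S)-carbinol results. 1,2-Reduction of the enone is expected to outrun conjugate reduction, and the ester is inert at this temperature.

**Step 2**
Reactants: 2 methyl (S)-3-hydroxycyclopent-1-ene-1-carboxylate
Product: 3 (S)-3-(2-hydroxypropan-2-yl)cyclopent-2-en-1-ol
Conditions: MeLi (3.5 equiv), Et2O/THF, −78 → 0 °C; then H2O
Reagents that add atoms: methyllithium, [Li]C
Why: Double 1,2-addition of an organolithium to the ester through the methyl ketone; the first equivalent forms the lithium alkoxide of the ring carbinol, which protects it. The stereocentre is not involved, and the alkene becomes an electron-rich allylic one.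

**Step 3**
Reactants: 3 (S)-3-(2-hydroxypropan-2-yl)cyclopent-2-en-1-ol
Product: 4 (1R,2S,5R)-5-(2-hydroxypropan-2-yl)bicyclo[3.1.0]hexan-2-ol
Conditions: Et2Zn (4 equiv), CH2I2 (4 equiv), CH2Cl2, −10 → 0 °C; then aq. NH4Cl
Reagents that add atoms: diiodomethane, ICI
Why: Hydroxyl-directed Simmons–Smith cyclopropanation (Furukawa variant); the zinc alkoxide of the rigid ring carbinol should deliver the carbenoid to its own face, so the cyclopropane forms cis to that hydroxyl and both ring-fusion centres are set. Any trans isomer must be removed here, because oxidation in step 4 would turn it into the enantiomer of 5.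

**Step 4**
Reactants: 4 (1R,2S,5R)-5-(2-hydroxypropan-2-yl)bicyclo[3.1.0]hexan-2-ol
Product: 5 (1R,5R)-5-(2-hydroxypropan-2-yl)bicyclo[3.1.0]hexan-2-one
Conditions: Pr4N[RuO4] (5 mol%), N-methylmorpholine N-oxide (1.5 equiv), 4 Å MS, CH2Cl2, rt
Reagents that add atoms: none
Why: Ley–Griffith oxidation of the secondary alcohol; the tertiary alcohol and the cyclopropane are inert under these neutral conditions. The carbinol centre is erased on purpose, leaving the ring fusion as the stereochemical anchor.

**Step 5**
Reactants: 5 (1R,5R)-5-(2-hydroxypropan-2-yl)bicyclo[3.1.0]hexan-2-one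
Product: 6 2-[(1R,5S)-4-methylidenebicyclo[3.1.0]hexan-1-yl]propan-2-ol
Conditions: Ph3PCH3Br (3 equiv), KOt-Bu (3 equiv), THF, 0 °C → rt
Reagents that add atoms: methyltriphenylphosphonium bromide, C[P+](c1ccccc1)(c1ccccc1)c1ccccc1.[Br-]
Why: Wittig methylenation of a cyclopropyl ketone, the standard way to a sabinene-type exocyclic alkene; excess ylide covers the free tertiary hydroxyl and the non-acidic medium spares the cyclopropane.

**Step 6**
Reactants: 6 2-[(1R,5S)-4-methylidenebicyclo[3.1.0]hexan-1-yl]propan-2-ol
Product: 7 2-[(1R,4S,5S)-4-methylbicyclo[3.1.0]hexan-1-yl]propan-2-ol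
Conditions: H2 (1 atm), 5% Rh/Al2O3, EtOAc, rt
Reagents that add atoms: none
Why: Heterogeneous hydrogenation of a 1,1-disubstituted alkene; the boat-shaped bicyclo[3.1.0]hexane shields the face that carries the cyclopropane methylene, so hydrogen should add from the opposite face and push the new methyl cis to the cyclopropane (4S). Rhodium on alumina is chosen because it rarely hydrogenolyses cyclopropanes.

**Step 7**
Reactants: 7 2-[(1R,4S,5S)-4-methylbicyclo[3.1.0]hexan-1-yl]propan-2-ol
Product: 8 (1R,4S,5S)-4-methyl-1-(prop-1-en-2-yl)bicyclo[3.1.0]hexane
Conditions: Burgess reagent (methyl N-(triethylammoniosulfonyl)carbamate, 1.5 equiv), toluene, 50 °C; product kept in solution (volatile)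
Reagents that add atoms: none
Why: Burgess dehydration, a syn elimination through the sulfamate ester; only the methyl groups carry β-hydrogens, so the isopropenyl group is the only possible alkene. The neutral medium without a nucleophilic counter-ion is meant to prevent opening of the cyclopropylcarbinyl system.

**Step 8**
Reactants: 8 (1R,4S,5S)-4-methyl-1-(prop-1-en-2-yl)bicyclo[3.1.0]hexane; 9 2-methylbut-3-yn-2-ol
Product: 10 (4S,5S)-guaia-1(10),7-dien-11-ol, i.e. 2-[(3S,3aS)-3,8-dimethyl-1,2,3,3a,4,7-hexahydroazulen-5-yl]propan-2-ol
Conditions: [Rh(CO)2Cl]2 (5 mol%), 9 (1.5 equiv, added slowly), ClCH2CH2Cl, 80 °C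
Reagents that add atoms: none
Why: This is an intermolecular rhodium-catalysed (5+2) cycloaddition of a vinylcyclopropane with an alkyne, a known reaction type for 1-substituted vinylcyclopropanes. Monovalent rhodium should bind the isopropenyl group in its s-cis conformer and cleave the C1–C6 bond oxidatively, giving a trivalent rhodacycle with a σ-bond to C6 and a π-allyl over C1–C10–C9. The alkyne then coordinates and inserts, forming C8–C9, and C(sp2)–C(sp3) reductive elimination forms C6–C7. The seven-membered ring is thus closed by a metal-templated two-bond annulation from an eight-membered rhodacycle, which also dictates the cis geometry of C1=C10 within the ring. No stereocentre is created; C4 and C5 do not take part and are carried through unchanged, while C1 becomes trigonal. The first selectivity needed is cleavage of C1–C6 and not C1–C5; C6 is the less substituted and more accessible carbon, and cleavage of C1–C5 would lead to a bridged ring with a bridgehead alkene. The second is alkyne orientation: the bulky carbinol carbon should stay away from the C8–C9 bond that forms during insertion, so it ends on C6. The fully substituted C1 favours the reactive s-cis conformer, which is what lets such intermolecular cases proceed.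

**Step 9**
Reactants: 10 (4S,5S)-guaia-1(10),7-dien-11-ol
Product: 12 (4S,5S,7S,8S)-guai-1(10)-ene-8,11-diol, via cyclic alkoxyborane 11 (not isolated)
Conditions: BH3·THF (2.0 equiv), THF, −10 → 0 °C; then NaOH, H2O2, 0 °C → rt
Reagents that add atoms: borane–tetrahydrofuran, [BH3-][O+]1CCCC1 (boron of 11); hydrogen peroxide, OO (O8 of 12)
Why: Hydroboration–oxidation; boron should go to the less substituted C8 and hydrogen to C7 in a syn addition, and oxidation with retention then gives the trans C7/C8 relationship. The ring fusion holds H5 axial on the convex face of the tub-shaped cyclohepta-1,4-diene, so borane is expected on that α face, away from the facing C1=C10 unit; the tetrasubstituted alkene reacts more slowly.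

**Step 10**
Reactants: 13 (E)-4-hydroxycinnamic acid
Product: 15 (E)-4-(tert-butyldimethylsilyloxy)cinnamic acid, via bis-silylated acid 14 (not isolated)
Conditions: TBSCl (2.3 equiv), imidazole (4.5 equiv), DMF, rt; then AcOH/THF/H2O, rt
Reagents that add atoms: tert-butyldimethylsilyl chloride, CC(C)(C)[Si](C)(C)Cl
Why: Silylation of both the phenol and the carboxyl, followed by hydrolysis of the silyl ester, which is far more labile than the aryl silyl ether; the alkene geometry is untouched.

**Step 11**
Reactants: 12 (4S,5S,7S,8S)-guai-1(10)-ene-8,11-diol; 15 (E)-4-(tert-butyldimethylsilyloxy)cinnamic acid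
Product: 16 (4S,5S,7S,8S)-11-hydroxyguai-1(10)-en-8-yl (E)-4-(tert-butyldimethylsilyloxy)cinnamate
Conditions: 15 (1.5 equiv), EDC·HCl (2 equiv), DMAP (1 equiv), CH2Cl2, 0 °C → rt, in the dark
Reagents that add atoms: none
Why: Steglich esterification; the secondary C8 hydroxyl is acylated while the tertiary C11 hydroxyl is too hindered to react. The acyl–oxygen bond is the one formed, so C8 keeps its configuration.

**Step 12**
Reactants: 16 (4S,5S,7S,8S)-11-hydroxyguai-1(10)-en-8-yl (E)-4-(tert-butyldimethylsilyloxy)cinnamate
Product: 17 (4S,5S,7S,8S)-11-hydroxyguai-1(10)-en-8-yl (E)-4-hydroxycinnamate (target)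
Conditions: Bu4NF (1.1 equiv), AcOH (1.2 equiv), THF, 0 °C, in the dark
Reagents that add atoms: none
Why: Fluoride cleavage of an aryl silyl ether, which is fast at 0 °C; the acetic acid buffer keeps the phenoxide from attacking the ester and protects the acid-sensitive alkene and tertiary alcohol from either extreme.

## Compound list

1 | methyl 3-oxocyclopent-1-ene-1-carboxylate | COC(=O)C1=CC(=O)CC1 | starting material
2 | methyl (S)-3-hydroxycyclopent-1-ene-1-carboxylate | COC(=O)C1=C[C@@H](O)CC1 | intermediate
3 | (S)-3-(2-hydroxypropan-2-yl)cyclopent-2-en-1-ol | CC(C)(O)C1=C[C@@H](O)CC1 | intermediate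
4 | (1R,2S,5R)-5-(2-hydroxypropan-2-yl)bicyclo[3.1.0]hexan-2-ol | CC(C)(O)[C@@]12CC[C@H](O)[C@@H]1C2 | intermediate
5 | (1R,5R)-5-(2-hydroxypropan-2-yl)bicyclo[3.1.0]hexan-2-one | CC(C)(O)[C@@]12CCC(=O)[C@@H]1C2 | intermediate
6 | 2-[(1R,5S)-4-methylidenebicyclo[3.1.0]hexan-1-yl]propan-2-ol | CC(C)(O)[C@@]12CCC(=C)[C@@H]1C2 | intermediate
7 | 2-[(1R,4S,5S)-4-methylbicyclo[3.1.0]hexan-1-yl]propan-2-ol | CC(C)(O)[C@@]12CC[C@H](C)[C@@H]1C2 | intermediate
8 | (1R,4S,5S)-4-methyl-1-(prop-1-en-2-yl)bicyclo[3.1.0]hexane | CC(=C)[C@@]12CC[C@H](C)[C@@H]1C2 | intermediate
9 | 2-methylbut-3-yn-2-ol | CC(C)(O)C#C | starting material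
10 | (4S,5S)-guaia-1(10),7-dien-11-ol | CC1=C2CC[C@H](C)[C@@H]2CC(C(C)(C)O)=CC1 | intermediate
11 | cyclic alkoxyborane (1,2-oxaborolane, B–H, boron on C8 and oxygen on C11, trans-fused at C7–C8) | CC1=C2CC[C@H](C)[C@@H]2C[C@H]3[C@H](C1)BOC3(C)C | intermediate
12 | (4S,5S,7S,8S)-guai-1(10)-ene-8,11-diol | CC1=C2CC[C@H](C)[C@@H]2C[C@H](C(C)(C)O)[C@@H](O)C1 | intermediate
13 | (E)-4-hydroxycinnamic acid | OC(=O)/C=C/c1ccc(O)cc1 | starting material
14 | tert-butyldimethylsilyl (E)-4-(tert-butyldimethylsilyloxy)cinnamate | CC(C)(C)[Si](C)(C)OC(=O)/C=C/c1ccc(O[Si](C)(C)C(C)(C)C)cc1 | intermediate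
15 | (E)-4-(tert-butyldimethylsilyloxy)cinnamic acid | OC(=O)/C=C/c1ccc(O[Si](C)(C)C(C)(C)C)cc1 | intermediate
16 | (4S,5S,7S,8S)-11-hydroxyguai-1(10)-en-8-yl (E)-4-(tert-butyldimethylsilyloxy)cinnamate | CC1=C2CC[C@H](C)[C@@H]2C[C@H](C(C)(C)O)[C@@H](OC(=O)/C=C/c2ccc(O[Si](C)(C)C(C)(C)C)cc2)C1 | intermediate
17 | (4S,5S,7S,8S)-11-hydroxyguai-1(10)-en-8-yl (E)-4-hydroxycinnamate | CC1=C2CC[C@H](C)[C@@H]2C[C@H](C(C)(C)O)[C@@H](OC(=O)/C=C/c2ccc(O)cc2)C1 | target

## Step count and least certain steps

Total step count: 12. Longest linear sequence: 11 steps (steps 1–9, 11 and 12; step 10 is a one-step side branch).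

**Step 8 (key step).** The most likely failures are insertion of the alkyne in the wrong orientation and competing cleavage of the C1–C5 bond. Isopropenyl-type vinylcyclopropanes are the least predictable class for orientation, and a ring-fused cyclopropane has not been examined in this reaction. The free tertiary hydroxyl may also slow turnover by binding rhodium, and the product may ionise at the allylic carbinol on prolonged heating.
Fallback: it sets out from 8 and 9 and returns at 10. Compound 9 is silylated (Et3SiCl, imidazole) to 2-methyl-2-(triethylsilyloxy)but-3-yne F1, a larger partner with no free hydroxyl. Cycloaddition of 8 with F1 under [Rh(CO)2Cl]2 should give the silyl ether of the dienol, (4S,5S)-11-(triethylsilyloxy)guaia-1(10),7-diene F2, and Bu4NF then releases 10. This changes the reaction partner so that orientation rests on a bulkier, non-coordinating group.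

**Step 3.** The tertiary zinc alkoxide on the side chain can also deliver the carbenoid, and it has no facial preference. Competing delivery to the face opposite the ring hydroxyl would lower the diastereoselectivity and, after step 4, the enantiomeric purity.
Fallback: it sets out from 3 and returns at 4. Compound 3 is bis-silylated (Me3SiCl, imidazole) to (S)-3-(trimethylsilyloxy)-1-[2-(trimethylsilyloxy)propan-2-yl]cyclopent-1-ene F3. The exposed secondary silyl ether is cleaved selectively (K2CO3, MeOH, 0 °C) to (S)-3-[2-(trimethylsilyloxy)propan-2-yl]cyclopent-2-en-1-ol F4. Cyclopropanation (Et2Zn, CH2I2), now directed by the only free hydroxyl, gives (1R,2S,5R)-5-[2-(trimethylsilyloxy)propan-2-yl]bicyclo[3.1.0]hexan-2-ol F5, and Bu4NF returns 4.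

**Step 9.** Poor facial selectivity would give the 7,8-bis-epimer, and excess borane could over-reduce by hydroborating the C1=C10 alkene. Both centres are set in one event, and a wrong outcome cannot be corrected afterwards through a C8 ketone, because that ketone would be β,γ-unsaturated and would conjugate under base.
Fallback: it sets out from 10 and returns at 12. The tertiary hydroxyl is silylated with (HMe2Si)2NH to (4S,5S)-11-(dimethylsilyloxy)guaia-1(10),7-diene F6. Intramolecular hydrosilylation (Pt2[(CH2=CHSiMe2)2O]3, toluene, 60 °C) can reach only the neighbouring C7=C8 alkene and should add syn, with silicon at C8, to give the C8–Si–O11 oxasilolane F7. Tamao oxidation (H2O2, KF, KHCO3, THF/MeOH) with retention then gives 12. The tether removes the chemoselectivity problem, and the bulkier metal-bound silane should discriminate the faces more sharply.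

**Step 7.** Ionisation to the cyclopropylcarbinyl cation may be followed by ring opening or ring expansion before the proton is lost.
Fallback: it sets out from 7 and returns at 8. Compound 7 is converted (NaH, CS2, MeI, THF) into O-{2-[(1R,4S,5S)-4-methylbicyclo[3.1.0]hexan-1-yl]propan-2-yl} S-methyl dithiocarbonate F8, and Chugaev thermolysis (toluene, 80–110 °C) gives 8 by a concerted syn elimination that involves no cation.

**Step 6.** Hydrogenolysis of the cyclopropane bond next to the alkene could compete with the hydrogenation. Migration of the alkene into the ring before reduction would do no harm, since the ring alkene is reduced from the same face.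
Fallback: it sets out from 6 and returns at 7. Reduction with diimide, generated from 2-nitrobenzenesulfonohydrazide and Et3N in CH2Cl2, is metal-free, cannot cleave the cyclopropane and should attack the same open face; it makes no new compound.

## Further compounds

F1 | step 8 | 2-methyl-2-(triethylsilyloxy)but-3-yne | CC(C)(O[Si](CC)(CC)CC)C#C
F2 | step 8 | (4S,5S)-11-(triethylsilyloxy)guaia-1(10),7-diene | CC1=C2CC[C@H](C)[C@@H]2CC(C(C)(C)O[Si](CC)(CC)CC)=CC1
F3 | step 3 | (S)-3-(trimethylsilyloxy)-1-[2-(trimethylsilyloxy)propan-2-yl]cyclopent-1-ene | CC(C)(O[Si](C)(C)C)C1=C[C@@H](O[Si](C)(C)C)CC1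
F4 | step 3 | (S)-3-[2-(trimethylsilyloxy)propan-2-yl]cyclopent-2-en-1-ol | CC(C)(O[Si](C)(C)C)C1=C[C@@H](O)CC1
F5 | step 3 | (1R,2S,5R)-5-[2-(trimethylsilyloxy)propan-2-yl]bicyclo[3.1.0]hexan-2-ol | CC(C)(O[Si](C)(C)C)[C@@]12CC[C@H](O)[C@@H]1C2
F6 | step 9 | (4S,5S)-11-(dimethylsilyloxy)guaia-1(10),7-diene | CC1=C2CC[C@H](C)[C@@H]2CC(C(C)(C)O[SiH](C)C)=CC1
F7 | step 9 | cyclic C8–Si–O11 dimethyl oxasilolane of (4S,5S,7S,8S)-guai-1(10)-ene-8,11-diol | CC1=C2CC[C@H](C)[C@@H]2C[C@H]3[C@H](C1)[Si](C)(C)OC3(C)C
F8 | step 7 | O-{2-[(1R,4S,5S)-4-methylbicyclo[3.1.0]hexan-1-yl]propan-2-yl} S-methyl dithiocarbonate | CC(C)(OC(=S)SC)[C@@]12CC[C@H](C)[C@@H]1C2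
F0 | step 6 | none | none
A1 | alternative 1 | seven-membered lactone: 7-methyl-7-[(S)-3-methylcyclopent-1-en-1-yl]oxepan-2-one carrying the C7/C8 acetonide, (S) at the tertiary allylic carbon | O=C1C[C@H]2[C@H](C[C@](C)(O1)C1=C[C@@H](C)CC1)OC(C)(C)OC2(C)C
A2 | alternative 1 | guai-1(10)-ene-8,11-diol acetonide 6-carboxylic acid | CC1=C2CC[C@H](C)[C@@H]2[C@H](C(=O)O)[C@H]3[C@H](C1)OC(C)(C)OC3(C)C
A3 | alternative 2 | trans-decalin 1β-mesylate (4β,10β-dimethyl, 5α-H) carrying the C7/C8 acetonide | CS(=O)(=O)O[C@@H]1CC[C@H](C)[C@@H]2C[C@H]3[C@H](C[C@@]12C)OC(C)(C)OC3(C)C
A4 | alternative 2 | guai-1(10)-ene-8,11-diol acetonide | CC1=C2CC[C@H](C)[C@@H]2C[C@H]3[C@H](C1)OC(C)(C)OC3(C)C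
A5 | alternative 3 | tertiary allylic methyl carbonate with tethered nitroalkane (cyclopentane bearing isopropenyl and carbonate on C1) | COC(=O)O[C@]1(C(C)=C)CC[C@H](C)[C@@H]1C[C@@H](C[N+](=O)[O-])C(C)(C)O[Si](CC)(CC)CC
A6 | alternative 3 | 8-nitro-11-(triethylsilyloxy)guai-1(10)-ene | CC1=C2CC[C@H](C)[C@@H]2C[C@H](C(C)(C)O[Si](CC)(CC)CC)[C@@H]([N+](=O)[O-])C1
A7 | alternative 3 | 11-(triethylsilyloxy)guai-1(10)-en-8-one | CC1=C2CC[C@H](C)[C@@H]2C[C@H](C(C)(C)O[Si](CC)(CC)CC)C(=O)C1
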